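In this closed, stirred vessel the substrate releases target and released group, and the released group can leave solution as crystals.

substrate 20 mM; time 6.0 s

    substrate ⇌ target + released group (K1 = 0.0025 M, k1 = 0.16 s⁻¹)
    crystals ⇌ released group, rate k2*(cs2 - [released group]) while solid is left; crystals form when [released group] > cs2 (cs2 = 0.25 mM, k2 = 0.89 s⁻¹)
    target ⇌ isomer of the product (K3 = 0.32, k3 = 0.12 s⁻¹)
    released group → by-product carried off (k4 = 0.032 s⁻¹)

- elm: doubling the dissolution coefficient of step 2, all else as stated
- ash: doubling the solubility in step 2, all else as stated

- for released group the crystals are counted in
- as a solid, counted per litre of solution: crystals
- run time (flask): 6.0 s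

* amount of target at 6.0 s, in percent of the substrate charged
* concentration of released group in solution at 0.60 s, in percent of saturation
* the change that raises the amount of target at 6.0 s, in percent of the substrate charged most ("none" if none brings more than 2 percentage points) (elm / ash / none)
* amount of target at 6.0 s, in percent of the substrate charged, after elm

Two chemists dispute what [released group] does, and both freeze it at a constant level. The first step then becomes pseudo-first-order, with forward constant 0.16 s⁻¹ and back constant equal to that constant over the equilibrium constant, times the level. Both also treat target and isomer as balanced, since the relaxation half-life of that pair, 1.40 s, is short against 6.0 s, so target is 75.8% of the pair. Substrate then relaxes at a rate λ, the forward constant plus the back constant times that share. The part turned by time t is the forward constant over λ, times what exp(−λt) leaves short of unity.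

The first chemist says crystals hold [released group] at the solubility, 0.25 mM. That gives 45.3% target, and doubling the dissolution coefficient gains nothing.

I side with the second. Crystals grow from the excess over solubility, and the opening release of 3.20 mM s⁻¹ needs an excess of 3.60 mM, which is more than the solubility. If half the substrate turns within the run, the level is 2.12 mM. This is the plateau level: the solubility plus the mean net release rate over the dissolution coefficient.

It gives λ = 0.263 s⁻¹ and target 36.6%, with 48.3% of the substrate turned, close to the assumed half. Elm lowers the plateau to 1.19 mM, giving target 40.6%, a gain of 4 percentage points. Ash raises it to 2.37 mM, a change of −0.97 points. So I choose elm. At 0.60 s the level is still climbing, and I put it at 634% of saturation.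

The forecast, with more target than mine, gives 40.5%, 585%, elm and 44.5%, reasoning that “crystallisation is slower than its release”.

The flask gives 40.2% target, and elm as the best change, with 43.7% target after elm. Its [released group] stands at 587% of saturation at 0.600 s. Elm brings 3.5 points and ash −0.92 points.

In the flask, [released group] reads 2.05 mM at 3.00 s, beside the plateau of 2.12 mM, and the elm flask gains 3.5 points against my 4 points. The flask is not at rest at 6.0 s. Left until 60.0 s, target rises to 70.3% and substrate falls to 7.24%, while crystals reach 17.2 mM. By then [released group] has come down to 0.250 mM, the solubility, which is the first chemist's level, so his view belongs to this late flask. The equilibrium constant over that level puts target over substrate at 10.0, and the flask reads 9.72.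

The numbers of this flask were drawn at random within sensible limits; the rest is arithmetic.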